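**Plan** (numbering: C1 angular C–Me, C2, C3, C4 = C(OH)iPr, C5 = fusion CH, C6 = CH–OAr, C7=C8(Me), C9 = CH–OAc, C10 = CH2; β = face of the C1 methyl)
1. Late cuts: the phenol silyl group, C9–OAc (formed with inversion), C7=C8, C8–CH3 and the C6 aroate. These lead back to a trans-fused hydroazulene-6,9-dione.
2. Enabling feature: in the seven-membered ring C6 and C9 are 1,4-oxygenated across C7–C8. They are also joined the other way round by C5–C1–C10, a 1,5-dicarbonyl path. This pattern results when the enol C5=C9 of a cyclopentane-1,3-dione (C6–C5–C9, bridged by C7–C8) adds to a C1=C10 alkene and the C5–C9 bond then breaks.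
3. Key cut: open C5–C1 and C9–C10 and restore C5–C9. This gives a 3-benzyloxy-cyclopent-2-enone that carries at C5 the free C4 carbinol (isopropyl) and the C3–C2–C1(Me)=C10 tether.
4. The dione ring (C6–C9) comes from furan through a furyl carbinol built on the C5 aldehyde. The chain comes from 2-isopropylglycidol and a methallyl nucleophile.
5. Forward order: chain, then the five-membered dione ring, then cyclopentane and cyclobutane together, then the cycloheptane by C5–C9 scission.
6. Stereochemistry: C4 from Sharpless epoxidation; C1 and C5 relayed from C4 in the photochemical step; C6 by hydroxyl-directed hydride delivery; C9 by substrate-controlled hydride addition followed by SN2 inversion.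

Key step: step 13

Assumption: hydride is taken to reach the C9 carbonyl of the enone from the α face, anti to the axial C1 methyl. The allylic alcohol is therefore planned as 9β and is inverted on acetylation.

Step 1
Reactants: 1 3-methylbutanal
Product: 2 3-methyl-2-methylidenebutanal
Conditions: 37% aq. HCHO, pyrrolidine (10 mol %), propionic acid (10 mol %), i-PrOH, 45 °C
Reagents that add atoms: formaldehyde, C=O
Why: Organocatalytic α-methylenation (Mannich condensation of the enamine with formaldehyde, then amine elimination) is general for β-branched aldehydes and stops at the 2-substituted acrolein because no α-hydrogen remains.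

Step 2
Reactants: 2 3-methyl-2-methylidenebutanal
Product: 3 3-methyl-2-methylidenebutan-1-ol
Conditions: NaBH4, CeCl3·7H2O, MeOH, 0 °C
Reagents that add atoms: none
Why: Luche reduction gives clean 1,2-addition of hydride to the enal, so the 1,1-disubstituted alkene needed for the epoxidation is kept.

Step 3
Reactants: 3 3-methyl-2-methylidenebutan-1-ol
Product: 4 [(2R)-2-(propan-2-yl)oxiran-2-yl]methanol
Conditions: Ti(OiPr)4 (10 mol %), D-(−)-diisopropyl tartrate (12 mol %), t-BuOOH, 4 Å MS, CH2Cl2, −20 °C
Reagents that add atoms: tert-butyl hydroperoxide, CC(C)(C)OO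
Why: In the catalytic Sharpless asymmetric epoxidation of a 2-substituted allylic alcohol, drawn with the hydroxymethyl group at the lower right, the D-(−)-tartrate complex delivers oxygen from above and sets C4 as R, while the catalytic protocol with sieves limits opening of the sensitive 2,2-disubstituted epoxide.

Step 4
Reactants: 4 [(2R)-2-(propan-2-yl)oxiran-2-yl]methanol; 5 (2-methylprop-2-en-1-yl)magnesium chloride
Product: 6 (2R)-5-methyl-2-(propan-2-yl)hex-5-ene-1,2-diol
Conditions: 5 (3 equiv), CuI (10 mol %), THF, −30 → 0 °C; then H2O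
Reagents that add atoms: none
Why: The copper-catalysed Grignard opening is an SN2 attack at the unhindered CH2 terminus (C3), so the C4–O bond and its configuration are untouched, and the Payne shift of the alkoxide is degenerate and returns the same enantiomer.

Step 5
Reactants: 6 (2R)-5-methyl-2-(propan-2-yl)hex-5-ene-1,2-diol
Product: 7 (2R)-2-hydroxy-5-methyl-2-(propan-2-yl)hex-5-enal
Conditions: (COCl)2, DMSO, CH2Cl2, −78 °C; Et3N, → 0 °C
Reagents that add atoms: none
Why: Swern oxidation converts only the primary alcohol, since the tertiary carbinol has no carbinol hydrogen, and it avoids the glycol cleavage that periodate or hypervalent-iodine oxidants could cause.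

Step 6
Reactants: 7 (2R)-2-hydroxy-5-methyl-2-(propan-2-yl)hex-5-enal
Product: 8 (2R)-2-(tert-butyldimethylsilyloxy)-5-methyl-2-(propan-2-yl)hex-5-enal
Conditions: TBSOTf, 2,6-lutidine, CH2Cl2, 0 °C → rt
Reagents that add atoms: tert-butyldimethylsilyl trifluoromethanesulfonate, CC(C)(C)[Si](C)(C)OS(=O)(=O)C(F)(F)F
Why: A silyl triflate with a hindered pyridine base silylates even congested tertiary alcohols, and the aldehyde has no α-hydrogen, so neither enol silane formation nor epimerisation can occur.

Step 7
Reactants: 8 (2R)-2-(tert-butyldimethylsilyloxy)-5-methyl-2-(propan-2-yl)hex-5-enal; 9 furan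
Product: 11 (2R)-2-(tert-butyldimethylsilyloxy)-1-(furan-2-yl)-5-methyl-2-(propan-2-yl)hex-5-en-1-ol (both carbinol epimers), via furan-2-yllithium 10 (not isolated)
Conditions: 9, n-BuLi, THF, −78 → 0 °C; 8, −78 °C; H2O quench at −78 °C
Reagents that add atoms: none
Why: This is the 1,2-addition of a heteroaryllithium to a non-enolisable aldehyde, the cold quench forestalls silyl migration between the vicinal oxygens, and the new C5 carbinol centre may be a mixture because it is ionised in the next step.

Step 8
Reactants: 11 (2R)-2-(tert-butyldimethylsilyloxy)-1-(furan-2-yl)-5-methyl-2-(propan-2-yl)hex-5-en-1-ol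
Product: 12 trans-4-hydroxy-5-[(3R)-3-(tert-butyldimethylsilyloxy)-2,6-dimethylhept-6-en-3-yl]cyclopent-2-en-1-one (both trans isomers)
Conditions: Dy(OTf)3 (10 mol %), t-BuOH/H2O (5:1), 80 °C
Reagents that add atoms: water, O
Why: In the Piancatelli rearrangement the furan-stabilised cation at C5 takes up water at the distal furan carbon, the ring opens to a hydroxypentadienyl cation and 4π conrotatory closure forms C5–C9, so the four furan carbons become C6–C9, while the trans C5/C9 centres are erased later and the weakly acidic medium spares the alkene and the silyl ether.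

Step 9
Reactants: 12 trans-4-hydroxy-5-[(3R)-3-(tert-butyldimethylsilyloxy)-2,6-dimethylhept-6-en-3-yl]cyclopent-2-en-1-one
Product: 13 2-[(3R)-3-(tert-butyldimethylsilyloxy)-2,6-dimethylhept-6-en-3-yl]cyclopent-4-ene-1,3-dione
Conditions: Dess–Martin periodinane, CH2Cl2, 0 °C → rt
Reagents that add atoms: none
Why: Dess–Martin oxidation of the allylic secondary alcohol runs under near-neutral conditions, and the ene-dione stays in its diketo form, so no enol is present to push out the C4 silyloxy group.

Step 10
Reactants: 13 2-[(3R)-3-(tert-butyldimethylsilyloxy)-2,6-dimethylhept-6-en-3-yl]cyclopent-4-ene-1,3-dione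
Product: 14 2-[(3R)-3-(tert-butyldimethylsilyloxy)-2,6-dimethylhept-6-en-3-yl]cyclopentane-1,3-dione (enol form)
Conditions: Zn dust, AcOH (5 equiv), CH2Cl2, 0 °C
Reagents that add atoms: none
Why: Zinc–acetic acid reduction is selective for the electron-poor ene-dione double bond over the isolated 1,1-disubstituted alkene, and the short cold exposure to a weak acid does not ionise the C4–O bond.

Step 11
Reactants: 14 2-[(3R)-3-(tert-butyldimethylsilyloxy)-2,6-dimethylhept-6-en-3-yl]cyclopentane-1,3-dione
Product: 15 3-(benzyloxy)-2-[(3R)-3-(tert-butyldimethylsilyloxy)-2,6-dimethylhept-6-en-3-yl]cyclopent-2-en-1-one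
Conditions: BnBr, K2CO3, acetone, rt
Reagents that add atoms: benzyl bromide, BrCc1ccccc1
Why: O-alkylation of the 1,3-dione enolate is the only open path, because C-benzylation at C5 would place two quaternary carbons side by side, and either oxygen gives the same compound since the ring is symmetric.

Step 12
Reactants: 15 3-(benzyloxy)-2-[(3R)-3-(tert-butyldimethylsilyloxy)-2,6-dimethylhept-6-en-3-yl]cyclopent-2-en-1-one
Product: 16 3-(benzyloxy)-2-[(3R)-3-hydroxy-2,6-dimethylhept-6-en-3-yl]cyclopent-2-en-1-one
Conditions: TBAF, THF, rt → 45 °C; chromatography on Et3N-deactivated silica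
Reagents that add atoms: none
Why: In this fluoride-induced desilylation the vinylogous ester tolerates basic fluoride, no acyl group is present that could migrate to O4, and the tertiary alkoxide cannot undergo retro-aldol cleavage because C5 is locked as an sp2 carbon of the enol ether.

Step 13
Reactants: 16 3-(benzyloxy)-2-[(3R)-3-hydroxy-2,6-dimethylhept-6-en-3-yl]cyclopent-2-en-1-one
Product: 19 (3R,3aR,8aR)-3-hydroxy-8a-methyl-3-(propan-2-yl)octahydroazulene-4,7-dione (trans-fused 6,9-dione; 4β-OH; 1β-Me; 5α-H), via benzyloxy photoadduct 17 (not isolated), via cyclobutanol 18 (not isolated)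
Conditions: hν (medium-pressure Hg lamp, Pyrex, λ > 290 nm), degassed cyclohexane/CH2Cl2 (9:1), 3 mM, 15 °C; evaporate; H2 (1 atm), 10% Pd/C, EtOAc, rt; then DBU (0.2 equiv), PhMe, rt
Reagents that add atoms: none
Why: The excited vinylogous ester crosses to its triplet, whose α-carbon C5 bonds to the internal alkene carbon C1 (5-exo-trig, the 1,5-closure favoured by a three-atom tether), and the resulting C9/C10 1,4-biradical collapses after spin inversion to the four-membered ring of 17, giving the straight and not the crossed adduct. This is the intramolecular de Mayo sequence known for 2-(pent-4-enyl)cyclopent-2-enones that carry an enol ester or enol ether at C3; hydrogenolysis of the benzyl ether frees cyclobutanol 18 under neutral conditions, and its retro-aldol C5–C9 scission merges the four-membered ring and the old five-membered ring into the cycloheptane-1,4-dione, so that ring arises by expansion rather than closure and the fragile C4–C5–C6 aldol unit never meets an alkoxide. C1 is set by the face of C5=C9 that the alkene reaches: in a non-polar solvent the C4 hydroxyl is hydrogen-bonded to the strongly accepting C6 carbonyl (six-membered array), which holds O4 on the C6 side, the tether over one face and the isopropyl group over the other, so O4 ends cis to C6 and to the C1 methyl. C5 and C9 of 17 follow from the geometric need for cis fusion of the cyclobutane to both five-membered rings. After scission C5 is re-set on ketonisation, and DBU should converge any cis isomer to the trans-fused epimer, which is expected to be the more stable one because it keeps C6 anti to the isopropyl group and retains the O4–H···O=C6 contact. The step needs face selectivity (free hydroxyl, aprotic medium), straight regiochemistry (tether length) and selective excitation (behind Pyrex only the enone absorbs).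

Step 14
Reactants: 19 trans-fused 4β-hydroxy-6,9-dione
Product: 20 (1R,4R,5S,6S)-4,6-dihydroxy-4-isopropyl-1-methyl-perhydroazulen-9-one (target numbering; 4β-OH; 6α-OH)
Conditions: Me4NBH(OAc)3 (5 equiv), MeCN/AcOH (1:1), −30 → −20 °C
Reagents that add atoms: none
Why: In the Evans–Saksena reduction, exchange of an acetate on boron for the C4 hydroxyl delivers hydride intramolecularly to the β face of the C6 carbonyl and gives the 6α-alcohol (anti-1,3-diol), while the unassisted C9 ketone is inert to triacetoxyborohydride.

Step 15
Reactants: 21 4-hydroxybenzoic acid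
Product: 23 4-(tert-butyldimethylsilyloxy)benzoic acid, via bis-silylated benzoate 22 (not isolated)
Conditions: TBSCl (2.3 equiv), imidazole, DMF, rt; then AcOH/THF/H2O (3:1:1), rt
Reagents that add atoms: tert-butyldimethylsilyl chloride, CC(C)(C)[Si](C)(C)Cl
Why: Exhaustive silylation followed by mild hydrolysis exploits the much greater lability of a silyl ester compared with an aryl silyl ether.

Step 16
Reactants: 20 4β,6α-dihydroxy-9-ketone; 23 4-(tert-butyldimethylsilyloxy)benzoic acid
Product: 24 6α-[4-(tert-butyldimethylsilyloxy)benzoyloxy]-4β-hydroxy-9-ketone (1R,4R,5S,6S)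
Conditions: DCC, DMAP, CH2Cl2, rt
Reagents that add atoms: none
Why: Steglich esterification acylates only the secondary C6 hydroxyl, with retention at C6, because the tertiary C4 hydroxyl is too hindered to react.

Step 17
Reactants: 24 6α-aroyloxy-4β-hydroxy-9-ketone
Product: 26 8-methyl derivative of 24 (C8 epimers), via dilithium enolate 25 (not isolated)
Conditions: LiN(iPr)2 (2.2 equiv), THF, −78 °C; MeI, DMPU, −78 → −40 °C; H2O
Reagents that add atoms: iodomethane, CI
Why: In this kinetic enolate alkylation the amide base removes a C8 proton rather than a C10 proton, which is shielded by the quaternary C1, the hindered lithium alkoxide at O4 is a spectator at low temperature, and the C8 epimer mixture is harmless because C8 becomes sp2 in the next step.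

Step 18
Reactants: 26 8-methyl-9-ketone
Product: 27 7-en-9-one (C7=C8–Me enone; 1R,4R,5S,6S)
Conditions: IBX, 4-methoxypyridine N-oxide, DMSO, rt
Reagents that add atoms: none
Why: IBX dehydrogenates the ketone through its enol, and only the C8 enol can lose a β-hydrogen (from C7) because C10 is attached to the fully substituted C1, so a single enone should form whatever the enolisation ratio.

Step 19
Reactants: 27 7-en-9-one
Product: 28 9β-allylic alcohol (9R)
Conditions: NaBH4, CeCl3·7H2O, MeOH, −78 → −40 °C
Reagents that add atoms: none
Why: In the Luche 1,2-reduction hydride should approach C9 from the α face, away from the axial C1 methyl that is 1,3-related to the carbonyl, which sets the 9β-alcohol.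

Step 20
Reactants: 28 9β-allylic alcohol
Product: 29 O-silyl target (9α-acetate; 9S)
Conditions: AcOH, PPh3, DIAD, PhMe, 0 °C → rt
Reagents that add atoms: acetic acid, CC(=O)O
Why: Mitsunobu esterification displaces the activated 9β-oxygen by SN2 attack of acetate from the open α face, which installs the ester and the 9S configuration in one operation while the tertiary alcohol and the masked phenol stay inert.

Step 21
Reactants: 29 O-silyl target
Product: 30 target CNP0305796.2 (1R,4R,5S,6S,9S)
Conditions: TBAF (1.1 equiv), AcOH (1.2 equiv), THF, 0 °C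
Reagents that add atoms: none
Why: Buffered fluoride cleaves the electron-poor aryl silyl ether rapidly, and the acetic acid buffer suppresses phenoxide- or fluoride-induced acyl transfer and loss of the two esters.

**Compound list**
1 | 3-methylbutanal | CC(C)CC=O | starting material
2 | 3-methyl-2-methylidenebutanal | CC(C)C(=C)C=O | intermediate
3 | 3-methyl-2-methylidenebutan-1-ol | CC(C)C(=C)CO | intermediate
4 | [(2R)-2-(propan-2-yl)oxiran-2-yl]methanol | OC[C@]1(C(C)C)CO1 | intermediate
5 | (2-methylprop-2-en-1-yl)magnesium chloride | CC(=C)C[Mg]Cl | starting material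
6 | (2R)-5-methyl-2-(propan-2-yl)hex-5-ene-1,2-diol | OC[C@](O)(C(C)C)CCC(C)=C | intermediate
7 | (2R)-2-hydroxy-5-methyl-2-(propan-2-yl)hex-5-enal | O=C[C@](O)(C(C)C)CCC(C)=C | intermediate
8 | (2R)-2-(tert-butyldimethylsilyloxy)-5-methyl-2-(propan-2-yl)hex-5-enal | O=C[C@](O[Si](C)(C)C(C)(C)C)(C(C)C)CCC(C)=C | intermediate
9 | furan | c1ccoc1 | starting material
10 | furan-2-yllithium | [Li]c1ccco1 | intermediate
11 | furyl carbinol (C5 epimers) | OC(c1ccco1)[C@](O[Si](C)(C)C(C)(C)C)(C(C)C)CCC(C)=C | intermediate
12 | trans-4-hydroxy-5-substituted cyclopent-2-enone | O=C1C=CC(O)C1[C@](O[Si](C)(C)C(C)(C)C)(C(C)C)CCC(C)=C | intermediate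
13 | 2-substituted cyclopent-4-ene-1,3-dione | O=C1C=CC(=O)C1[C@](O[Si](C)(C)C(C)(C)C)(C(C)C)CCC(C)=C | intermediate
14 | 2-substituted cyclopentane-1,3-dione (enol) | OC1=C(C(=O)CC1)[C@](O[Si](C)(C)C(C)(C)C)(C(C)C)CCC(C)=C | intermediate
15 | benzyl vinylogous ester, O4-silylated | O=C1CCC(OCc2ccccc2)=C1[C@](O[Si](C)(C)C(C)(C)C)(C(C)C)CCC(C)=C | intermediate
16 | benzyl vinylogous ester with free C4 carbinol (photosubstrate) | O=C1CCC(OCc2ccccc2)=C1[C@](O)(C(C)C)CCC(C)=C | intermediate
17 | tricyclic photoadduct (C5–C1 and C9–C10 formed; 9-OBn) | O=C1CC[C@]2(OCc3ccccc3)C[C@@]4(C)CC[C@@](O)(C(C)C)[C@@]124 | intermediate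
18 | tricyclic cyclobutanol (9-OH) | O=C1CC[C@]2(O)C[C@@]4(C)CC[C@@](O)(C(C)C)[C@@]124 | intermediate
19 | trans-fused 4β-hydroxy-hydroazulene-6,9-dione | O=C1C[C@@]2(C)CC[C@@](O)(C(C)C)[C@@H]2C(=O)CC1 | intermediate
20 | 4β,6α-dihydroxy-9-ketone | O=C1C[C@@]2(C)CC[C@@](O)(C(C)C)[C@@H]2[C@@H](O)CC1 | intermediate
21 | 4-hydroxybenzoic acid | OC(=O)c1ccc(O)cc1 | starting material
22 | tert-butyldimethylsilyl 4-(tert-butyldimethylsilyloxy)benzoate | CC(C)(C)[Si](C)(C)OC(=O)c1ccc(O[Si](C)(C)C(C)(C)C)cc1 | intermediate
23 | 4-(tert-butyldimethylsilyloxy)benzoic acid | OC(=O)c1ccc(O[Si](C)(C)C(C)(C)C)cc1 | intermediate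
24 | 6α-aroyloxy-4β-hydroxy-9-ketone | O=C1C[C@@]2(C)CC[C@@](O)(C(C)C)[C@@H]2[C@@H](OC(=O)c3ccc(O[Si](C)(C)C(C)(C)C)cc3)CC1 | intermediate
25 | dilithium C8 enolate / C4 alkoxide | [Li]OC=1C[C@@]2(C)CC[C@@](O[Li])(C(C)C)[C@@H]2[C@@H](OC(=O)c3ccc(O[Si](C)(C)C(C)(C)C)cc3)CC=1 | intermediate
26 | 8-methyl-9-ketone (C8 epimers) | O=C1C[C@@]2(C)CC[C@@](O)(C(C)C)[C@@H]2[C@@H](OC(=O)c3ccc(O[Si](C)(C)C(C)(C)C)cc3)CC1C | intermediate
27 | 8-methyl-7-en-9-one | O=C1C[C@@]2(C)CC[C@@](O)(C(C)C)[C@@H]2[C@@H](OC(=O)c3ccc(O[Si](C)(C)C(C)(C)C)cc3)C=C1C | intermediate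
28 | 9β-allylic alcohol | O[C@@H]1C[C@@]2(C)CC[C@@](O)(C(C)C)[C@@H]2[C@@H](OC(=O)c3ccc(O[Si](C)(C)C(C)(C)C)cc3)C=C1C | intermediate
29 | O-silyl target (9α-acetate) | CC(=O)O[C@H]1C[C@@]2(C)CC[C@@](O)(C(C)C)[C@@H]2[C@@H](OC(=O)c3ccc(O[Si](C)(C)C(C)(C)C)cc3)C=C1C | intermediate
30 | CNP0305796.2 | CC(=O)O[C@H]1C[C@@]2(C)CC[C@@](O)(C(C)C)[C@@H]2[C@@H](OC(=O)c2ccc(O)cc2)C=C1C | target

**Step count:** 21 steps in total. The longest linear sequence is 20 steps (steps 1–14 and 16–21).

**Steps most likely to fail**

Step 13. Face discrimination may erode if the hydrogen bond to the C6 carbonyl is not maintained in the reacting conformer. The alkene would then also add with O4 turned towards C9. Ketonisation may also stall at the cis ring fusion, or the aldol unit may unravel during equilibration. The fallback replaces the hydrogen bond by a covalent tether and sets out from 16. Exchange with Et2BOMe (THF, rt, MeOH removed) would give the diethylboron chelate of the photosubstrate F1. In F1 boron is bound to O4 and coordinated to the C6 carbonyl, the six-membered chelate familiar from the Narasaka–Prasad reduction. This fixes O4 on the C6 side and shifts the absorption to longer wavelength. Irradiation (λ about 350–366 nm, CH2Cl2, −40 °C) would give the boron-bound photoadduct F2. Repeated evaporation from MeOH strips the boron and comes back to the route at 17, which is hydrogenolysed as before.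

Step 8. Ionisation next to the quaternary silyloxy carbon may be sluggish. A 1,2-alkyl shift from C4 or loss of the silyl ether may then compete with the electrocyclisation. The fallback closes the same C5–C9 bond by an anionic aldol instead of a cationic 4π process and sets out from 6.
- TsCl in pyridine would give the primary tosylate F3.
- NaH would close it to (2R)-2-(3-methylbut-3-en-1-yl)-2-(propan-2-yl)oxirane F4.
- Furan-2-yllithium would open the CH2 terminus to (3S)-3-(furan-2-ylmethyl)-2,6-dimethylhept-6-en-3-ol F5.
- TBSOTf with 2,6-lutidine would give its silyl ether F6.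
- Photooxygenation (O2, tetraphenylporphyrin, hν, CH2Cl2, −78 °C) would give the furan endoperoxide F7.
- Me2S would reduce it to the (Z)-4-oxo-enal F8, and a pH 8 phosphate buffer would effect the intramolecular aldol addition, coming back to the route at 12.

Step 19. Hydride delivery may occur to both faces of the C9 carbonyl, or mainly to the β face. In that case the inversion planned for step 20 would lead to the wrong epimer. The fallback relies on reagent control and retention and sets out from 27. (R)-Me-CBS oxazaborolidine with catecholborane (PhMe, −78 °C), which treats the α-methylalkenyl side as the large group, would give the 9α-allylic alcohol F9. Ac2O, pyridine and DMAP would then acetylate it without touching C9 and come back to the route at 29.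

Further compounds
F1 | step 13 | diethylboron chelate of the photosubstrate | O=C1CCC(OCc2ccccc2)=C1[C@](OB(CC)CC)(C(C)C)CCC(C)=C
F2 | step 13 | boron-bound photoadduct | O=C1CC[C@]2(OCc3ccccc3)C[C@@]4(C)CC[C@@](OB(CC)CC)(C(C)C)[C@@]124
F3 | step 8 | (2R)-2-hydroxy-5-methyl-2-(propan-2-yl)hex-5-en-1-yl 4-methylbenzenesulfonate | Cc1ccc(cc1)S(=O)(=O)OC[C@](O)(C(C)C)CCC(C)=C
F4 | step 8 | (2R)-2-(3-methylbut-3-en-1-yl)-2-(propan-2-yl)oxirane | C1O[C@@]1(C(C)C)CCC(C)=C
F5 | step 8 | (3S)-3-(furan-2-ylmethyl)-2,6-dimethylhept-6-en-3-ol | c1coc(C[C@](O)(C(C)C)CCC(C)=C)c1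
F6 | step 8 | tert-butyldimethylsilyl ether of F5 | c1coc(C[C@](O[Si](C)(C)C(C)(C)C)(C(C)C)CCC(C)=C)c1
F7 | step 8 | furan endoperoxide of F6 | C12C=CC(C[C@](O[Si](C)(C)C(C)(C)C)(C(C)C)CCC(C)=C)(OO1)O2
F8 | step 8 | (Z)-4-oxo-enal from F7 | O=C/C=C\C(=O)C[C@](O[Si](C)(C)C(C)(C)C)(C(C)C)CCC(C)=C
F9 | step 19 | 9α-allylic alcohol (9S) | O[C@H]1C[C@@]2(C)CC[C@@](O)(C(C)C)[C@@H]2[C@@H](OC(=O)c3ccc(O[Si](C)(C)C(C)(C)C)cc3)C=C1C
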